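At early times the left-handed product follows the catalyst: at 0.250 h birch holds 1.6% and elm 8.1%, a ratio of 5.06 against a catalyst ratio of 5.45.

| flask | left-handed substrate | right-handed substrate | partner | protic impurity | free catalyst | remark | time |
|---|---|---|---|---|---|---|---|
| birch | 48 mM | 48 mM | 57.6 mM | 14.4 mM | 0.88 mM | run made earlier |  |
| elm | 48 mM | 48 mM | 57.6 mM | 14.4 mM | 4.8 mM | run made earlier |  |
| delta | 48 mM | 48 mM | 57.6 mM | 14.4 mM | 0.72 mM |  | 6.0 h |
| theta | 48 mM | 48 mM | 57.6 mM | 14.4 mM | 3.0 mM |  | 6.0 h |

| run | time / h | right-handed substrate / % | left-handed substrate / % | left-handed product / % |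
|---|---|---|---|---|
| birch | 0.250 | 49.7 | 48.7 | 1.6 |
| birch | 0.833 | 46.4 | 45.8 | 4.7 |
| birch | 1.33 | 47.1 | 43.6 | 8.9 |
| birch | 2.00 | 46.6 | 41.6 | 8.8 |
| birch | 3.00 | 47.6 | 38.7 | 11.2 |
| elm | 0.250 | 45.2 | 41.9 | 8.1 |
| elm | 0.417 | 48.2 | 40.5 | 10.8 |
| elm | 0.833 | 43.5 | 36.1 | 13.5 |
| elm | 1.50 | 40.8 | 32.9 | 18.0 |
| elm | 3.00 | 40.9 | 28.3 | 21.3 |

(standard deviation of a reading: 1 percentage point)

- free catalyst is single-handed; left-handed substrate and right-handed substrate are mirror images of each other, charged as a racemate, each of them at the stated concentration
- an excess is below zero if the other one leads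

- which one finishes higher in excess of right-handed substrate over left-handed substrate among what is left of the two ("neither" within 2 percentage points) (delta / theta / neither)
- excess of right-handed substrate over left-handed substrate among what is left of the two at the end, delta
- excess of right-handed substrate over left-handed substrate among what is left of the two at the end, theta

I count turnovers. The turnover count (turnover number) is the left-handed product formed per catalyst charged, and at 3.00 h birch gives 12.2 and elm 4.26. A second way uses a different column, the left-handed substrate lost per catalyst charged, and gives 12.3 and 4.34. The two ways agree within the scatter, so I trust the count.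

Elm's count is lower, as it would be if free catalyst is lost in pairs; the product should then follow catalyst-hours, charged [free catalyst] times time. With birch at 3.00 h as the unit of catalyst-hours, elm stands at 0.758 after 0.417 h with 10.8% of product and at 1.51 after 0.833 h with 13.5%, and birch's 11.2% lies between these two readings.

Delta has 1.64 of these units, so I read elm at 0.833 h and expect a count of 18.0. Theta has 6.82, beyond elm's last reading at 5.45, so I take that reading as the nearest. Elm's selectivity factor reads 2.83, and with it I reckon excesses of 10.5% for delta and 18.2% for theta.

The forecast says theta, with 10.7% (8.5% to 13%) for delta and 20.4% (16.5% to 24%) for theta, a little apart from mine, and its ground is that “death second order in catalyst fits well”.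

    partner + free catalyst + left-handed substrate → free catalyst + left-handed product (k = 3500 L² mol⁻² h⁻¹)
    partner + free catalyst + right-handed substrate → free catalyst + right-handed product (k = 1300 L² mol⁻² h⁻¹)
    2 free catalyst → spent catalyst A (k = 220 L mol⁻¹ h⁻¹)
    free catalyst → spent catalyst B (k = 0.210 h⁻¹)
    partner + protic impurity → quenched reagent (k = 4.10 L mol⁻¹ h⁻¹)

The flasks give 8.16% in delta and 16.0% in theta, so theta finishes higher, and each value lies just below the low end of its forecast range. The counts are 15.3 in delta, below my 18.0, and 6.42 in theta. Pairing of free catalyst has a first half-life at charge of 0.758 h in theta, shorter than the 3.30 h of the single-molecule loss, but 3.16 h in delta, about the same. A neighbour of theta charged with 230 mM of partner ends with the same 5.15% of free catalyst as theta, yet its count reaches 14.5 and its excess 63.0%, against 16.0% in theta.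

The earlier runs and the new flask are calculated on assumed constants; noise was put on by code.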